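**Assumptions (one line):** The Roche ester, TBSCl, 2-(triphenylphosphoranylidene)propanal, diethyl benzylphosphonate, tert-butyl 2-(diethoxyphosphoryl)propanoate, glyoxylic acid, Ghosez reagent, PhNTf2 and EtMgBr are commercial. In the intramolecular Diels–Alder (IMDA) I assume the all-E, endo-(CO2tBu) transition state, with the methyl-bearing tether carbon setting the face. Minor diastereomers are removed by chromatography.

## Retrosynthetic overview
1. The target acid comes from its tert-butyl ester (last step is tBu cleavage). The ring C=C bearing the ethyl group comes from the ring ketone via enol triflate and Fe-catalysed ethylation.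
2. Both rings form together in one IMDA of a conjugated tetraene–enedione. The five-membered ring closes through the three-atom tether and the six-membered ring through the diene/dienophile. The four new stereocentres, including the vicinal quaternary carbons, are set in this step.
3. The IMDA precursor comes from Negishi-type acylation of an alkylzinc (from a primary iodide) with mono-tBu mesaconoyl chloride.
4. The iodide carries the full polyene. It is built from (R)-Roche ester (the only purchased stereocentre, which becomes C3-Me) by three Wittig reactions with 2-(triphenylphosphoranylidene)propanal, then an HWE olefination with a benzylphosphonate.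

## Route

**Step 1**
Reactants: 1 methyl (2R)-3-hydroxy-2-methylpropanoate (Roche ester); 2 tert-butyldimethylsilyl chloride
Product: 3 methyl (2R)-3-(TBS-oxy)-2-methylpropanoate
Conditions: 2, imidazole, DMF, 0 °C → rt
Reagents that add atoms: tert-butyldimethylsilyl chloride, CC(C)(C)[Si](C)(C)Cl
Why: Silylation of the primary alcohol; the stereocentre is untouched.

**Step 2**
Reactants: 3
Product: 4 (2R)-3-(TBS-oxy)-2-methylpropanal
Conditions: DIBAL-H (1.1 equiv), CH2Cl2, −78 °C
Reagents that add atoms: none
Why: Partial DIBAL reduction of the ester through a stable aluminium hemiacetal; the α-methyl aldehyde is used immediately to avoid epimerisation.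

**Step 3**
Reactants: 4; 5 2-(triphenylphosphoranylidene)propanal
Product: 6 (2E,4S)-5-(TBS-oxy)-2,4-dimethylpent-2-enal
Conditions: 5 (1.3 equiv), toluene, 80 °C
Reagents that add atoms: 2-(triphenylphosphoranylidene)propanal, CC(C=O)=P(c1ccccc1)(c1ccccc1)c1ccccc1
Why: A stabilised-ylide Wittig reaction gives the E-trisubstituted enal; the α-stereocentre is retained (R becomes S only because the CIP priorities change).

**Step 4**
Reactants: 6; 5
Product: 7 (2E,4E,6S)-7-(TBS-oxy)-2,4,6-trimethylhepta-2,4-dienal
Conditions: 5 (1.5 equiv), toluene, 110 °C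
Reagents that add atoms: 2-(triphenylphosphoranylidene)propanal, CC(C=O)=P(c1ccccc1)(c1ccccc1)c1ccccc1
Why: A second stabilised-ylide Wittig olefination extends the chain by one E-C(Me)=CH unit and fixes the second alkene geometry.

**Step 5**
Reactants: 7; 5
Product: 8 (2E,4E,6E,8S)-9-(TBS-oxy)-2,4,6,8-tetramethylnona-2,4,6-trienal
Conditions: 5 (2 equiv), toluene, 110 °C, dark
Reagents that add atoms: 2-(triphenylphosphoranylidene)propanal, CC(C=O)=P(c1ccccc1)(c1ccccc1)c1ccccc1
Why: A third stabilised-ylide Wittig gives the all-E trienal; this sets the geometry of the C=C bond that becomes the diene terminus (outside CH=C substituent) and of the side-chain C(Me)=CH.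

**Step 6**
Reactants: 8; 9 diethyl benzylphosphonate
Product: 10 tert-butyl-dimethyl-[(2S,3E,5E,7E,9E)-2,4,6,8-tetramethyl-10-phenyldeca-3,5,7,9-tetraen-1-yl]oxysilane
Conditions: 9 (1.5 equiv), KOtBu, THF, 0 °C → rt
Reagents that add atoms: diethyl benzylphosphonate, CCOP(=O)(OCC)Cc1ccccc1
Why: Horner–Wadsworth–Emmons olefination of the enal with the benzylphosphonate gives the E-styryl terminus of the polyene.

**Step 7**
Reactants: 10
Product: 11 (2S,3E,5E,7E,9E)-2,4,6,8-tetramethyl-10-phenyldeca-3,5,7,9-tetraen-1-ol
Conditions: TBAF, THF, 0 °C → rt, dark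
Reagents that add atoms: none
Why: Fluoride cleaves the primary TBS ether; the polyene and the allylic stereocentre are unaffected by these mildly basic conditions.

**Step 8**
Reactants: 11; 12 iodine
Product: 13 (2S,3E,5E,7E,9E)-1-iodo-2,4,6,8-tetramethyl-10-phenyldeca-3,5,7,9-tetraene
Conditions: PPh3, imidazole, 12, CH2Cl2, 0 °C, dark
Reagents that add atoms: iodine, II
Why: Appel-type (Garegg–Samuelsson) SN2 iodination at the unhindered primary carbon; the neighbouring stereocentre is not involved, and the iodine is consumed by PPh3 so polyene isomerisation is minimised.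

**Step 9**
Reactants: 14 tert-butyl 2-(diethoxyphosphoryl)propanoate; 15 glyoxylic acid
Product: 16 (2E)-4-tert-butoxy-3-methyl-4-oxobut-2-enoic acid (mono-tert-butyl mesaconate)
Conditions: 14, LiOH·H2O (2.2 equiv), THF/H2O, rt; then 15 (50% aq.)
Reagents that add atoms: tert-butyl 2-(diethoxyphosphoryl)propanoate, CCOP(=O)(OCC)C(C)C(=O)OC(C)(C)C; glyoxylic acid, O=CC(=O)O
Why: An HWE reaction gives the E-trisubstituted alkene, with the free acid on the CH end and the tBu ester on the CMe end, which is the regiochemistry needed in the dienophile.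

**Step 10**
Reactants: 16; 17 Ghosez reagent (1-chloro-N,N,2-trimethylprop-1-en-1-amine)
Product: 18 (2E)-4-tert-butoxy-3-methyl-4-oxobut-2-enoyl chloride
Conditions: 17, CH2Cl2, 0 °C → rt; concentrate and use crude
Reagents that add atoms: Ghosez reagent, CC(C)=C(Cl)N(C)C
Why: Neutral acid-chloride formation leaves the tBu ester intact and does not isomerise the alkene.

**Step 11**
Reactants: 13; 18
Product: 19 tert-butyl (2E,6R,7E,9E,11E,13E)-2,6,8,10,12-pentamethyl-4-oxo-14-phenyltetradeca-2,7,9,11,13-pentaenoate (IMDA precursor)
Conditions: (i) Zn dust, LiCl, I2 (cat.), THF, 40 °C; (ii) 18, Pd(PPh3)4 (5 mol%), THF, 0 °C → rt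
Reagents that add atoms: 18, ClC(=O)/C=C(\C)C(=O)OC(C)(C)C
Why: Knochel-type zinc insertion into the primary iodide followed by Pd-catalysed Negishi acylation joins the polyene, the three-atom tether (with the methyl stereocentre) and the E-enedione dienophile; the alkylzinc tolerates the ester and the polyene.

**Step 12**
Reactants: 19
Product: 20 tert-butyl 3,4,6,7-tetramethyl-1-oxo-6-[(1E,3E)-2-methyl-4-phenylbuta-1,3-dien-1-yl]-2,3,3a,6,7,7a-hexahydro-1H-indene-7-carboxylate, trans-fused (configuration as in the compound list)
Conditions: toluene (0.01 M), BHT (cat.), 140–150 °C, sealed tube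
Reagents that add atoms: none
Why: In this intramolecular Diels–Alder reaction the suprafacial addition preserves the E,E-diene and E-dienophile geometries, so the two outside groups (the tether carbon and the dienyl chain) end up cis to each other and to the endo CO2tBu. The three-atom tether enforces the trans-fused hydrindane, and the existing methyl-bearing carbon biases the face, so the four new stereocentres are set relative to it. Both rings form in this one step.

**Step 13**
Reactants: 20; 21 PhNTf2 (N-phenylbis(trifluoromethanesulfonimide))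
Product: 22 enol triflate (cyclopentenyl triflate at the former ketone carbon, C1=C2)
Conditions: KHMDS, THF, −78 °C; then 21, −78 → 0 °C
Reagents that add atoms: N-phenylbis(trifluoromethanesulfonimide), O=S(=O)(N(c1ccccc1)S(=O)(=O)C(F)(F)F)C(F)(F)F
Why: Kinetic enolisation occurs at the unhindered CH2, not at the ring-fusion methine next to the quaternary centre, so the triflate sits on the required C1=C2 bond and the ring-fusion stereocentre is not epimerised.

**Step 14**
Reactants: 22; 23 ethylmagnesium bromide
Product: 24 tert-butyl ester of the target (ethyl-cyclopentene)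
Conditions: 23 (2 equiv), Fe(acac)3 (5 mol%), THF/NMP, 0 °C
Reagents that add atoms: ethylmagnesium bromide, CC[Mg]Br
Why: Fe-catalysed Kumada-type cross-coupling of an alkenyl triflate with an alkyl Grignard puts the ethyl group on C1 with the alkene position retained; the hindered tBu ester and the polyene are not attacked.

**Step 15**
Reactants: 24
Product: 25 Zyggomphic acid B
Conditions: TMSOTf, 2,6-lutidine, CH2Cl2, 0 °C; then aq. pH 5 buffer workup
Reagents that add atoms: none
Why: Silylative, non-protic cleavage of the tBu ester (via the TMS ester, which hydrolyses on workup) frees the hindered acid without saponification and without strong protic acid that would damage the polyene; no stereocentre is involved.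

## Compound list
1 | methyl (2R)-3-hydroxy-2-methylpropanoate (Roche ester) | COC(=O)[C@H](C)CO | starting material
2 | tert-butyldimethylsilyl chloride | CC(C)(C)[Si](C)(C)Cl | starting material
3 | methyl (2R)-3-(TBS-oxy)-2-methylpropanoate | COC(=O)[C@H](C)CO[Si](C)(C)C(C)(C)C | intermediate
4 | (2R)-3-(TBS-oxy)-2-methylpropanal | O=C[C@H](C)CO[Si](C)(C)C(C)(C)C | intermediate
5 | 2-(triphenylphosphoranylidene)propanal | CC(C=O)=P(c1ccccc1)(c1ccccc1)c1ccccc1 | starting material
6 | (2E,4S)-5-(TBS-oxy)-2,4-dimethylpent-2-enal | C[C@H](CO[Si](C)(C)C(C)(C)C)/C=C(\C)C=O | intermediate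
7 | (2E,4E,6S)-7-(TBS-oxy)-2,4,6-trimethylhepta-2,4-dienal | C[C@H](CO[Si](C)(C)C(C)(C)C)/C=C(\C)/C=C(\C)C=O | intermediate
8 | (2E,4E,6E,8S)-9-(TBS-oxy)-2,4,6,8-tetramethylnona-2,4,6-trienal | C[C@H](CO[Si](C)(C)C(C)(C)C)/C=C(\C)/C=C(\C)/C=C(\C)C=O | intermediate
9 | diethyl benzylphosphonate | CCOP(=O)(OCC)Cc1ccccc1 | starting material
10 | tetraene TBS ether, tert-butyl-dimethyl-[(2S,3E,5E,7E,9E)-2,4,6,8-tetramethyl-10-phenyldeca-3,5,7,9-tetraen-1-yl]oxysilane | C[C@H](CO[Si](C)(C)C(C)(C)C)/C=C(\C)/C=C(\C)/C=C(\C)/C=C/c1ccccc1 | intermediate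
11 | (2S,3E,5E,7E,9E)-2,4,6,8-tetramethyl-10-phenyldeca-3,5,7,9-tetraen-1-ol | C[C@H](CO)/C=C(\C)/C=C(\C)/C=C(\C)/C=C/c1ccccc1 | intermediate
12 | iodine | II | starting material
13 | (2S,3E,5E,7E,9E)-1-iodo-2,4,6,8-tetramethyl-10-phenyldeca-3,5,7,9-tetraene | C[C@H](CI)/C=C(\C)/C=C(\C)/C=C(\C)/C=C/c1ccccc1 | intermediate
14 | tert-butyl 2-(diethoxyphosphoryl)propanoate | CCOP(=O)(OCC)C(C)C(=O)OC(C)(C)C | starting material
15 | glyoxylic acid | O=CC(=O)O | starting material
16 | (2E)-4-tert-butoxy-3-methyl-4-oxobut-2-enoic acid | OC(=O)/C=C(\C)C(=O)OC(C)(C)C | intermediate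
17 | Ghosez reagent | CC(C)=C(Cl)N(C)C | starting material
18 | (2E)-4-tert-butoxy-3-methyl-4-oxobut-2-enoyl chloride | ClC(=O)/C=C(\C)C(=O)OC(C)(C)C | intermediate
19 | IMDA precursor, tert-butyl (2E,6R,7E,9E,11E,13E)-2,6,8,10,12-pentamethyl-4-oxo-14-phenyltetradeca-2,7,9,11,13-pentaenoate | C[C@H](CC(=O)/C=C(\C)C(=O)OC(C)(C)C)/C=C(\C)/C=C(\C)/C=C(\C)/C=C/c1ccccc1 | intermediate
20 | trans-fused hydrindanone IMDA adduct | O=C1C[C@@H](C)[C@@H]2C(C)=C[C@](C)(/C=C(C)/C=C/c3ccccc3)[C@](C)(C(=O)OC(C)(C)C)[C@@H]12 | intermediate
21 | N-phenylbis(trifluoromethanesulfonimide) | O=S(=O)(N(c1ccccc1)S(=O)(=O)C(F)(F)F)C(F)(F)F | starting material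
22 | enol triflate | FC(F)(F)S(=O)(=O)OC1=C[C@@H](C)[C@@H]2C(C)=C[C@](C)(/C=C(C)/C=C/c3ccccc3)[C@](C)(C(=O)OC(C)(C)C)[C@@H]12 | intermediate
23 | ethylmagnesium bromide | CC[Mg]Br | starting material
24 | tert-butyl ester of Zyggomphic acid B | CCC1=C[C@@H](C)[C@@H]2C(C)=C[C@](C)(/C=C(C)/C=C/c3ccccc3)[C@](C)(C(=O)OC(C)(C)C)[C@@H]12 | intermediate
25 | Zyggomphic acid B | CCC1=C[C@@H](C)[C@@H]2C(C)=C[C@](C)(/C=C(C)/C=C/c3ccccc3)[C@](C)(C(=O)O)[C@@H]12 | target

## Totals
Total steps: 15. Longest linear sequence: 13 (steps 1–8, then 11–15).

## Three steps most likely to fail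
1. **Step 12 (IMDA).** Two fully substituted carbons must bond to form vicinal quaternary centres from a hindered diene terminus, so the reaction may be slow, give endo/exo or ring-fusion mixtures, or lead to polyene decomposition.
   - Fallback (changes approach): use the des-methyl dienophile (commercial mono-tBu fumaroyl chloride in place of 18, skipping steps 9–10). Run the IMDA to form only one quaternary centre, then do the ketone → triflate → ethyl sequence (steps 13–14) first, and finally install the C7 methyl by tBu-ester enolate methylation (LiHMDS, MeI) so that no ketone enolisation competes.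
2. **Step 11 (Pd-catalysed acylation of the alkylzinc).** The highly electrophilic enoyl chloride and the enedione product may undergo conjugate addition, alkene isomerisation or early cyclisation.
   - Fallback (changes approach): convert iodide 13 to its Grignard reagent and add it to tBuO2C–C(Me)=CH–CHO (from tBuO2C–C(Me)=PPh3 and aqueous glyoxal). Then oxidise the allylic alcohol with Dess–Martin periodinane to give the same enedione 19.
3. **Step 15 (tBu cleavage).** The ester is neopentyl-like and flanked by a quaternary carbon, while the tetraene is acid-sensitive, so cleavage may be slow or destroy the polyene.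
   - Fallback (changes approach): carry a 2-(trimethylsilyl)ethyl ester instead of tBu from step 9 onward (HWE with the TMSE phosphonopropionate). The final deprotection is then fluoride-induced β-elimination (TBAF, THF), which does not attack the hindered carbonyl and needs no acid.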